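## Retrosynthetic overview

1. Only the hexasubstituted resorcylate ring has to be built, since the phenyl ring is bought. It is cut [3+3] at C2–C3 and C5–C6.
2. C3–C4–C5 is the symmetrical ketone 3, which already carries both prenyl groups on its two α-carbons. C6–C1–C2 is the β-chloroalkylidene malonate 7, which carries the phenethyl group, the ester and the future C2–OH carbon.
3. Ketone 3 comes from 6-methylhept-5-en-2-one 1 and prenyl bromide 2 by kinetic enolate alkylation.
4. Compound 7 comes from dimethyl malonate 4 and 3-phenylpropanoyl chloride 5, by C-acylation to 6 and then deoxychlorination.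
5. Ring order in the key flask: a transient 2-pyranone ring (9) closes first through oxygen. Base then transposes it into the benzene ring of 10 (the new step).

**Assumption:** the SMILES holds no stereocentre and no E/Z-stereogenic alkene (both alkenes end in CMe2). The target is therefore achiral, and the request for a single enantiomer needs no stereocontrol.

**Ring numbering used below:** C1 CO2Me, C2 OH, C3 prenyl, C4 OH, C5 prenyl, C6 CH2CH2Ph.

## Route

**Step 1**
Reactants: 1 6-methylhept-5-en-2-one; 2 1-bromo-3-methylbut-2-ene (prenyl bromide)
Product: 3 2,10-dimethylundeca-2,9-dien-6-one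
Conditions: LiN(iPr)2 (1.05 equiv, commercial solution), THF, −78 °C; then 2 (1.1 equiv), DMPU, −78 → 0 °C
Reagents that add atoms: none
Why: Kinetic enolate alkylation: the hindered amide removes the less hindered CH3 proton at −78 °C, and the terminal enolate displaces bromide at the primary allylic carbon of 2 (SN2) to give the symmetrical ketone, with no stereocentre formed.

**Step 2**
Reactants: 4 dimethyl malonate; 5 3-phenylpropanoyl chloride
Product: 6 dimethyl 2-(3-phenylpropanoyl)propanedioate
Conditions: MgCl2 (1.0 equiv), Et3N (2.0 equiv), MeCN, 0 → 23 °C; 1 M HCl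
Reagents that add atoms: none
Why: Soft-enolisation C-acylation of a malonate (crossed Claisen-type condensation): the chelated magnesium enolate is acylated at carbon only, and the acidic product is held as its chelate, which stops over-acylation.

**Step 3**
Reactants: 6 dimethyl 2-(3-phenylpropanoyl)propanedioate
Product: 7 dimethyl 2-(1-chloro-3-phenylpropylidene)propanedioate
Conditions: POCl3 (neat, 6 equiv), Bu3N (1.0 equiv), 105 °C; ice water
Reagents that add atoms: phosphoryl chloride, O=P(Cl)(Cl)Cl
Why: Deoxychlorination of a β-dicarbonyl enol: O-phosphorylation of the fully enolised acylmalonate makes a dichlorophosphate leaving group that chloride replaces by addition–elimination, the two identical esters rule out E/Z isomers, and the substrate holds nothing sensitive to hot POCl3.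

**Step 4**
Reactants: 3 2,10-dimethylundeca-2,9-dien-6-one; 7 dimethyl 2-(1-chloro-3-phenylpropylidene)propanedioate
Product: 10 methyl 2,4-dihydroxy-3,5-bis(3-methylbut-2-en-1-yl)-6-(2-phenylethyl)benzoate, via keto alkylidenemalonate 8 (not isolated), via 2-pyranone 9 (not isolated)
Conditions: 3 (1.1 equiv), LiN(SiMe3)2 (2.2 equiv), THF, −78 °C; 7 (1.0 equiv), −78 → 23 °C; then LiN(SiMe3)2 (1.5 equiv), 55 °C; cold 1 M HCl
Reagents that add atoms: none
Why: Proposed new method: this is an anionic formal [3+3] benzannulation in which an unactivated symmetrical dialkyl ketone is the C3–C4–C5 1,3-dinucleophile and a β-chloroalkylidene malonate is the C6–C1–C2 1,3-dielectrophile; the lithium enolate of 3 (symmetry removes any regiochemical choice) adds to the doubly activated alkene of 7 and expels chloride (addition–elimination, C5–C6 bond); the second equivalent of base holds the very acidic adduct 8 as a delocalised enolate, whose oxygen closes on the cis ester on warming to give 9 with loss of methoxide, and up to here the sequence parallels the known 2-pyranone-3-carboxylate synthesis from ketone enolates and alkoxymethylene malonates; the new event is that further base removes a proton from the 6-CH2 of 9, and the trienolate opens by E1cB loss of the ring oxygen as an enolate to give a (Z)-dienylketene enolate; that species closes irreversibly at carbon (oxyanion-accelerated 6π electrocyclisation, equivalent to enolate C-acylation of the ketene, C2–C3 bond) and tautomerises to the resorcylate dianion, the thermodynamic sink; deprotonation at the 4-CH2 of 9 is reversible and unproductive, the strongly basic acid-free medium leaves both prenyl alkenes untouched, and no stereocentre remains; the closest known reaction types are the Michael–Dieckmann synthesis of dihydroresorcylates from enones and malonates, base-induced pyranone-to-resorcinol ring transformations of polyketide models, and the dienylketene electrocyclisation of Danheiser-type benzannulations.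

## Compound list

1 | 6-methylhept-5-en-2-one | CC(=O)CCC=C(C)C | starting material
2 | 1-bromo-3-methylbut-2-ene (prenyl bromide) | CC(C)=CCBr | starting material
3 | 2,10-dimethylundeca-2,9-dien-6-one | CC(C)=CCCC(=O)CCC=C(C)C | intermediate
4 | dimethyl malonate (dimethyl propanedioate) | COC(=O)CC(=O)OC | starting material
5 | 3-phenylpropanoyl chloride | O=C(Cl)CCc1ccccc1 | starting material
6 | dimethyl 2-(3-phenylpropanoyl)propanedioate | COC(=O)C(C(=O)OC)C(=O)CCc1ccccc1 | intermediate
7 | dimethyl 2-(1-chloro-3-phenylpropylidene)propanedioate | COC(=O)C(C(=O)OC)=C(Cl)CCc1ccccc1 | intermediate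
8 | dimethyl 2-[9-methyl-4-(3-methylbut-2-en-1-yl)-5-oxo-1-phenyldec-8-en-3-ylidene]propanedioate (racemic, not isolated) | COC(=O)C(C(=O)OC)=C(CCc1ccccc1)C(CC=C(C)C)C(=O)CCC=C(C)C | intermediate
9 | methyl 6-(4-methylpent-3-en-1-yl)-5-(3-methylbut-2-en-1-yl)-2-oxo-4-(2-phenylethyl)-2H-pyran-3-carboxylate (not isolated) | COC(=O)C1=C(CCc2ccccc2)C(CC=C(C)C)=C(CCC=C(C)C)OC1=O | intermediate
10 | methyl 2,4-dihydroxy-3,5-bis(3-methylbut-2-en-1-yl)-6-(2-phenylethyl)benzoate (achiral) | COC(=O)c1c(O)c(CC=C(C)C)c(O)c(CC=C(C)C)c1CCc1ccccc1 | target

## Step count and risks

Total step count: 4.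
Longest linear sequence: 3 steps (4 + 5 → 6 → 7 → 10). The other branch is 1 + 2 → 3 → 10.

**Step 4 (the proposed new step).**
- The addition–elimination at a tetrasubstituted acceptor may be slow and lose out to γ-deprotonation of 7.
- The cascade may stop at 9.
- The amide base may attack the lactone.

The fallback uses known chemistry only. It sets out from 4 and comes back at 10. 3-Phenylpropanal and Ph3P=CHC(O)CH3 (Wittig olefination, toluene, 80 °C) give (E)-6-phenylhex-3-en-2-one F1. Compound 4 and this enone with NaOMe in MeOH at reflux (Michael addition–Dieckmann condensation) give racemic methyl 2-hydroxy-4-oxo-6-(2-phenylethyl)cyclohex-2-ene-1-carboxylate F2. Br2 in DMF (0 °C, then 80 °C; bromination–dehydrobromination) aromatises it to methyl 2,4-dihydroxy-6-(2-phenylethyl)benzoate F3. Allyl bromide and K2CO3 in DMF at 60 °C give methyl 6-(2-phenylethyl)-2,4-bis(prop-2-en-1-yloxy)benzoate F4. Heating in N,N-diethylaniline at 195 °C brings about a double aromatic Claisen rearrangement. Every pathway (ortho shift, or ortho shift followed by Cope shift to the para carbon) converges, because an allyl group is unchanged by allylic inversion. The product is methyl 2,4-dihydroxy-6-(2-phenylethyl)-3,5-di(prop-2-en-1-yl)benzoate F5. Double cross-metathesis with excess 2-methylbut-2-ene then gives 10. This uses second-generation Grubbs catalyst (H2IMes)(PCy3)Cl2Ru=CHPh (5 mol %) in CH2Cl2 at 40 °C.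

**Step 1.** Some internal enolate and enolate exchange can give the regioisomeric and doubly alkylated ketones, which are hard to separate from 3. The fallback sets out from 2 and comes back at 3. Dimethyl 3-oxopentanedioate is converted to its bis-enolate with NaH (2.1 equiv) in THF at 0 °C and alkylated with 2 (2.05 equiv), once at each activated carbon. This gives dimethyl 2,4-bis(3-methylbut-2-en-1-yl)-3-oxopentanedioate F6 as a mixture of diastereomers. Saponification with NaOH in aqueous MeOH, acidification to pH 4 and warming to 50 °C cause double decarboxylation to 3. The position of both prenyl groups is fixed by the activating esters.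

**Step 3.** Hot POCl3 with amine may cause dehydrochlorination or tar formation instead of clean chloride exchange. The fallback sets out from 6 and comes back at 8, inside step 4. It keeps the enol oxygen and turns it into the leaving group at low temperature. Tf2O and Et3N in CH2Cl2 at −78 °C give dimethyl 2-[3-phenyl-1-(trifluoromethylsulfonyloxy)propylidene]propanedioate F7. This replaces 7 in step 4 and gives 8 by the same addition–elimination, with triflate leaving.

## Further compounds

F1 | step 4 | (E)-6-phenylhex-3-en-2-one | CC(=O)/C=C/CCc1ccccc1
F2 | step 4 | methyl 2-hydroxy-4-oxo-6-(2-phenylethyl)cyclohex-2-ene-1-carboxylate (racemic, both stereocentres erased in the next operation) | COC(=O)C1C(CCc2ccccc2)CC(=O)C=C1O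
F3 | step 4 | methyl 2,4-dihydroxy-6-(2-phenylethyl)benzoate | COC(=O)c1c(O)cc(O)cc1CCc1ccccc1
F4 | step 4 | methyl 6-(2-phenylethyl)-2,4-bis(prop-2-en-1-yloxy)benzoate | COC(=O)c1c(OCC=C)cc(OCC=C)cc1CCc1ccccc1
F5 | step 4 | methyl 2,4-dihydroxy-6-(2-phenylethyl)-3,5-di(prop-2-en-1-yl)benzoate | COC(=O)c1c(O)c(CC=C)c(O)c(CC=C)c1CCc1ccccc1
F6 | step 1 | dimethyl 2,4-bis(3-methylbut-2-en-1-yl)-3-oxopentanedioate (mixture of diastereomers) | COC(=O)C(CC=C(C)C)C(=O)C(CC=C(C)C)C(=O)OC
F7 | step 3 | dimethyl 2-[3-phenyl-1-(trifluoromethylsulfonyloxy)propylidene]propanedioate | COC(=O)C(C(=O)OC)=C(CCc1ccccc1)OS(=O)(=O)C(F)(F)F
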